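# Proposed synthesis of the (3R)-isoflavanquinone CNP0241224.1 by chromium-templated benzannulation of ring B

## Analysis of the target

The target (24) is an isoflavanquinone. It is a chroman whose benzo ring (ring A, C4a to C8a) carries methoxy groups at C5 and C7 and a prenyl group at C6, and whose dihydropyran ring (ring C: O1, C2, C3, C4) bears a 2-hydroxy-1,4-benzoquinone (ring B, C1' to C6') at C3. Ring B has carbonyls at C2' and C5', the hydroxyl at C4', the second prenyl group at C3' and its only hydrogen at C6'. C3 is the sole stereocentre, a tertiary C–H of R configuration flanked by C2H2–O1, C4H2–C4a and C1'; with no second stereo element to relay from, it has to be set by absolute control. The sensitive groups are the two trisubstituted prenyl alkenes (acid, electrophilic oxidants, unselective hydrogenation), the hydroxyquinone (nucleophiles, reduction, acid-induced closure of the C4' hydroxyl onto the C3' prenyl group) and the electron-rich ring A. The C3–H bond is also sensitive: it is γ to the C5' carbonyl through C1'=C6' and can be lost by tautomerisation to a quinone methide. The real difficulty is ring B, in which five of six positions are substituted, three adjacent ones (C2', C3', C4') as oxygen/prenyl/oxygen, and in which C4'–O must end as a hydroxyl while C2'–O and C5'–O end as carbonyls. The strategy reads ring B as four pieces: C2' as a metal carbene carbon, C5' as a carbonyl ligand, the C1'=C6' edge as a 1-(chroman-3-yl)vinyl group, and the C3'/C4' prenyl–oxygen pair as a prenylated alkoxyalkyne. A chromium-templated benzannulation of these pieces gives the C2'/C5' oxygen pair as a 4-methoxyphenol, the direct precursor of the quinone.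

## Retrosynthetic reasoning

**24 to 23.** The C4' hydroxyl is traced back to an ethyl ether. In quinone 23 the C4'–OEt group is a vinylogous ester of the C2' carbonyl, so aqueous base can exchange it by addition–elimination at C4' without touching the aryl methyl ethers of ring A. The free hydroxyquinone therefore appears only in the last step.

**23 to 22.** The quinone is cut back to the 4-methoxyphenol 22, in which C5' carries the hydroxyl and C2' the methoxy group. This para pair is oxidised far more easily than ring A, whose three oxygens are meta to each other, so a mild one-electron oxidant should act on ring B alone.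

**22 to 18 and 21 (key disconnection).** Three ring B bonds are cut: C2'–C3', C4'–C5' and C5'–C6'. This leaves the alkenyl(methoxy)carbene complex 18 (C2', C1', C6'), the ynol ether 21 (C3', C4') and one carbonyl ligand of the metal (C5'). The cut is made here because it places all five ring B substituents in one operation and leaves each oxygen in a different form: methoxy at C2' from the carbene, ethoxy at C4' from the alkyne, hydroxyl at C5' from the ligand. The forward reaction has to insert the alkyne with its prenyl-bearing carbon on the carbene carbon, insert the ligand at the ethoxy-bearing carbon and close the ring by electrocyclisation.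

**21 to 19 and 3.** The propargylic C–C bond of 21 is cut to the acetylide 20 of ethoxyacetylene 19 and prenyl bromide 3. One alkylation fixes the prenyl group on the carbon that becomes C3'.

**18 to 14 and 15.** The C1'–C2' bond and the O–methyl bond of the carbene are cut. The carbene carbon comes from a carbonyl ligand of 15 attacked by the vinyllithium 16, and the acylmetalate 17 is methylated on oxygen. The vinyllithium is traced to the sulfonylhydrazone 14 of a methyl ketone, since fragmentation of such a hydrazone gives exactly the 1-substituted vinyl anion and leaves C3 untouched.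

**14 to 11.** Hydrazone 14 comes from methyl ketone 13, the ketone from the N-methoxy-N-methylamide 12, and the amide from acid 11. These are functional group changes at the carbon attached to C3. They are chosen so that the α-stereocentre never meets a strong base while a free ketone is present.

**11 to 10.** The C3 stereocentre is traced to the C3=C4 double bond of the chromene acid 10. The carboxyl group on C3 is the handle by which a chiral ruthenium diphosphine catalyst can distinguish the two faces of that bond, and the two prenyl alkenes carry no such handle.

**10 to 7 and 8.** Ring C is cut at O1–C2 and C3–C4, which gives salicylaldehyde 7 and acrylonitrile 8. A conjugate addition/aldol condensation pair joins them to nitrile 9, which is hydrolysed to 10.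

**7 to 1 and 3.** The formyl group of 7 is removed to give phenol 6, whose two ortho positions are equivalent. The C6 prenyl group (C4 of the phenol) is then cut to aryllithium 4 and prenyl bromide 3. The lithium sits between two methoxy groups in silyl ether 2, made from 3,5-dimethoxyphenol 1. Ring A is thus built by ordinary arene chemistry before any sensitive group exists.

## Alternatives that were turned down

**Alternative 1: twofold aromatic Claisen rearrangement.** Both aryl–CH2 bonds of the prenyl groups (at C6 and at C3') are cut, tracing them to 1,1-dimethylallyl ethers on the C5 and C2' oxygens of a preformed isoflavan, the bis-ether A2. On heating, each ether would deliver its terminal carbon to the only free ortho position (C6, because C4a is quaternary; C3', because C1' is quaternary). The allyl inversion turns the tertiary ether into a linear prenyl group and gives the diol A1.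

- For: both prenyl positions are fixed by intramolecular delivery, one operation installs both groups, and no organometallic or stoichiometric metal reagent is needed. On regiochemical certainty of prenyl placement this plan is stronger than the chosen one.
- Against: the step builds no ring and no stereocentre, so the whole isoflavan with C3 set and five oxygens differentiated must exist first. Each tertiary ether costs about two steps (propargylic etherification and semi-hydrogenation). A1 has a free hydroxyl next to each prenyl group, the arrangement that closes onto the alkene under heat or traces of acid. The C5 hydroxyl must then be methylated while the C2' hydroxyl is kept for oxidation, and oxidation followed by hydrolysis of the C4' methyl ether is still required.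
- Comparison: the chosen route places the ring A prenyl group before any ring is built, brings the ring B prenyl group in with the alkyne, and differentiates the three ring B oxygens in the same step that makes the ring.

**Alternative 2: Danheiser benzannulation of ring A.** Ring A is cut at C8a–C4a, C5–C6 and C8–C8a, with ring C opened at O1–C2. The partners are the cyclobutenone A4 and the ynol ether A5, which already carries C3 and the complete ring B. Heating would open A4 to a vinylketene. Ketene–alkyne [2+2] addition, a second four-electron opening and a six-electron closure would then give phenol A3, whose free C8a hydroxyl would close ring C after desilylation.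

- For: the cascade is metal-free and convergent, and the orientation of the ketene/ynol ether addition is better established than alkyne orientation in a chromium benzannulation. On these points it is the stronger plan.
- Against: the cascade builds the ring that is easy to obtain from a phloroglucinol derivative. The hard ring B must be supplied complete, as a 2',4',5'-trimethoxy-3'-prenyl arene. The stereocentre has to be set in the acyclic chain of A5, a long and acid-sensitive partner. The end game must oxidatively demethylate a non-phenolic ring B in the presence of the more electron-rich ring A and two prenyl groups, with nothing in the structure to favour ring B. Ring closure and oxidation add further steps after A3.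
- Comparison: the chosen plan uses its key step on ring B and delivers it as a phenol that is oxidised selectively.

**Alternative 3: ortho-quinone methide/azolium enolate annulation.** Ring C is cut at C3–C4 and at the acyl C2–O1 bond, which gives ring A as the ortho-quinone methide A7 and ring B as the acyl imidazole A8. A chiral triazolium-derived carbene would turn A8 into an azolium enolate. Its carbon (C3) adds to the exocyclic methylene (C4) of A7, and the phenoxide O1 acylates at C2, giving the dihydrocoumarin A6.

- For: a single catalytic step joins two fragments of similar size, closes ring C and sets C3. In convergence and in combining ring formation with stereocontrol it is stronger than the chosen route, which sets C3 in a separate hydrogenation.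
- Against: C3 of A6 is α to a lactone carbonyl and α to an aryl group, a far more acidic position than any the chosen route passes through, and it is formed under the base that releases A7. With C4 unsubstituted there is no second stereocentre to hold it. The lactone carbonyl must be removed in two or three further steps. The unsubstituted methide A7 is prone to self-condensation. A8 needs the complete prenylated trimethoxy ring B, so the same unselective final oxidation as in Alternative 2 returns.
- Comparison: the chosen route keeps C3 next to a carboxylate, an amide and briefly an alkyl ketone under neutral or weakly acidic conditions, and makes ring B instead of importing it.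

Key step: step 12

Assumption: the (R)-BINAP ligand in step 6 is assigned by analogy with the facial preference of (E)-2-alkyl-3-substituted acrylic acids under BINAP–ruthenium dicarboxylate catalysis; if the chromene acid responds in the opposite sense, the (S)-ligand is used with no other change.

## Route

Step 1
Reactants: 1 3,5-dimethoxyphenol
Product: 2 (3,5-dimethoxyphenoxy)triisopropylsilane
Conditions: i-Pr3SiCl, imidazole, DMF, rt
Reagents that add atoms: chlorotriisopropylsilane, CC(C)[Si](Cl)(C(C)C)C(C)C
Why: Standard silylation of a phenol; the bulky silyl ether neither directs nor allows lithiation at its own ortho positions, which leaves the position between the two methoxy groups as the site for step 2.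

Step 2
Reactants: 2 (3,5-dimethoxyphenoxy)triisopropylsilane; 3 prenyl bromide (1-bromo-3-methylbut-2-ene)
Product: 6 3,5-dimethoxy-4-(3-methylbut-2-en-1-yl)phenol, via aryllithium 4 (not isolated), via prenylated silyl ether 5 (not isolated)
Conditions: n-BuLi, TMEDA, THF, 0 °C to rt; CuBr·SMe2 (10 mol %), 3, −78 °C to rt; then Bu4NF, rt
Reagents that add atoms: none
Why: Directed ortho-metalation at the carbon flanked by both methoxy groups, then copper-catalysed SN2 allylation at the primary carbon of 3 (the fully substituted γ-carbon disfavours allylic transposition); fluoride then cleaves the aryl silyl ether in the same flask.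

Step 3
Reactants: 6 3,5-dimethoxy-4-(3-methylbut-2-en-1-yl)phenol
Product: 7 2-hydroxy-4,6-dimethoxy-5-(3-methylbut-2-en-1-yl)benzaldehyde
Conditions: (CH2O)n, MgCl2, Et3N, MeCN, reflux; cold dilute HCl work-up
Reagents that add atoms: paraformaldehyde (as formaldehyde), C=O
Why: Magnesium phenoxide-directed ortho-formylation (Casnati–Skattebøl); the two ortho positions of 6 are equivalent, so only one aldehyde can form, and the medium is not acidic enough to harm the prenyl group, which has no free hydroxyl beside it.

Step 4
Reactants: 7 2-hydroxy-4,6-dimethoxy-5-(3-methylbut-2-en-1-yl)benzaldehyde; 8 acrylonitrile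
Product: 9 5,7-dimethoxy-6-(3-methylbut-2-en-1-yl)-2H-chromene-3-carbonitrile
Conditions: DABCO (0.5 equiv), 8 (neat), 80 °C
Reagents that add atoms: none
Why: Amine-catalysed Baylis–Hillman/oxa-Michael annulation of a salicylaldehyde with an acrylic acceptor; O1–C2 forms by conjugate addition, C3–C4 by aldol addition, and loss of water gives the 2H-chromene of ring C.

Step 5
Reactants: 9 5,7-dimethoxy-6-(3-methylbut-2-en-1-yl)-2H-chromene-3-carbonitrile
Product: 10 5,7-dimethoxy-6-(3-methylbut-2-en-1-yl)-2H-chromene-3-carboxylic acid
Conditions: NaOH (10% aq), EtOH, reflux; then 1 M HCl, 0 °C, to pH 3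
Reagents that add atoms: sodium hydroxide, [Na+].[OH-]; water, O
Why: Alkaline hydrolysis of a conjugated nitrile to the carboxylate; the prenyl group and the aryl ethers are inert to base, and the short cold acidification cannot cyclise a prenyl group flanked by two methoxy groups.

Step 6
Reactants: 10 5,7-dimethoxy-6-(3-methylbut-2-en-1-yl)-2H-chromene-3-carboxylic acid
Product: 11 (3S)-5,7-dimethoxy-6-(3-methylbut-2-en-1-yl)chromane-3-carboxylic acid
Conditions: H2 (10 atm), Ru(OAc)2[(R)-BINAP] (1 mol %), MeOH, 25 °C
Reagents that add atoms: none
Why: Carboxylate-directed asymmetric hydrogenation of an α,β-unsaturated acid by a divalent ruthenium BINAP dicarboxylate; the chiral diphosphine selects the face of the chelated C3=C4 bond and so sets C3, while the isolated prenyl alkene, which cannot chelate, should be left alone.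

Step 7
Reactants: 11 (3S)-5,7-dimethoxy-6-(3-methylbut-2-en-1-yl)chromane-3-carboxylic acid
Product: 12 (3S)-N-methoxy-N-methyl-5,7-dimethoxy-6-(3-methylbut-2-en-1-yl)chromane-3-carboxamide
Conditions: MeNHOMe·HCl, EDC·HCl, 4-methylmorpholine, CH2Cl2, 0 °C to rt
Reagents that add atoms: N,O-dimethylhydroxylamine hydrochloride, CNOC.Cl
Why: Carbodiimide amidation to the Weinreb amide; the weak amine base should not enolise the activated acid, so the α-stereocentre at C3 should be kept.

Step 8
Reactants: 12 (3S)-N-methoxy-N-methyl-5,7-dimethoxy-6-(3-methylbut-2-en-1-yl)chromane-3-carboxamide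
Product: 13 1-[(3S)-5,7-dimethoxy-6-(3-methylbut-2-en-1-yl)chroman-3-yl]ethan-1-one
Conditions: MeMgBr, THF, −20 to 0 °C; cold aq NH4Cl
Reagents that add atoms: methylmagnesium bromide, C[Mg]Br
Why: Weinreb ketone synthesis; the chelated tetrahedral magnesium adduct persists until the quench, so there is no over-addition and the epimerisable ketone, which could also lose the O1 aryloxide by β-elimination, is never exposed to the basic reagent.

Step 9
Reactants: 13 1-[(3S)-5,7-dimethoxy-6-(3-methylbut-2-en-1-yl)chroman-3-yl]ethan-1-one
Product: 14 N'-[(1E)-1-[(3R)-5,7-dimethoxy-6-(3-methylbut-2-en-1-yl)chroman-3-yl]ethylidene]-2,4,6-triisopropylbenzenesulfonohydrazide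
Conditions: 2,4,6-(i-Pr)3C6H2SO2NHNH2, MeOH, AcOH (cat.), rt
Reagents that add atoms: 2,4,6-triisopropylbenzenesulfonohydrazide, CC(C)c1cc(C(C)C)c(S(=O)(=O)NN)c(C(C)C)c1
Why: Condensation of a ketone with a sulfonyl hydrazide under weakly acidic conditions at room temperature; the E isomer, with the sulfonylamino nitrogen on the methyl side, is expected, and the change of descriptor from S to R reflects only the lower rank of C=N against C2, not a change at C3.

Step 10
Reactants: 14 N'-[(1E)-1-[(3R)-5,7-dimethoxy-6-(3-methylbut-2-en-1-yl)chroman-3-yl]ethylidene]-2,4,6-triisopropylbenzenesulfonohydrazide; 15 Cr(CO)6 (chromium hexacarbonyl, zerovalent chromium)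
Product: 18 pentacarbonyl{methoxy[1-((3R)-5,7-dimethoxy-6-(3-methylbut-2-en-1-yl)chroman-3-yl)ethenyl]carbene}chromium (zerovalent chromium), via vinyllithium 16 (not isolated), via lithium acylchromate 17 (not isolated)
Conditions: n-BuLi (2.05 equiv), THF, −78 to 0 °C; 15, THF, 0 °C to rt; then Me3OBF4, CH2Cl2/H2O, 0 °C
Reagents that add atoms: trimethyloxonium tetrafluoroborate, C[O+](C)C.F[B-](F)(F)F
Why: Shapiro reaction followed by Fischer carbene synthesis: the second equivalent of base removes a methyl proton syn to the sulfonylamide nitrogen (kinetically and geometrically favoured over the C3–H), the dianion loses sulfinate and N2 to give the 1-substituted vinyllithium, this adds to a carbonyl ligand of 15, and the acylmetalate is methylated on oxygen. The triisopropylphenyl group blocks ortho-lithiation of the sulfonyl arene and allows fragmentation at 0 °C.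

Step 11
Reactants: 19 ethoxyacetylene; 3 prenyl bromide (1-bromo-3-methylbut-2-ene)
Product: 21 1-ethoxy-5-methylhex-4-en-1-yne, via lithium ethoxyacetylide 20 (not isolated)
Conditions: n-BuLi, THF, −78 °C; 3, DMPU, −78 °C to rt
Reagents that add atoms: none
Why: Alkylation of a lithium alkoxyacetylide with a reactive primary allylic bromide in the presence of a dipolar cosolvent; SN2 attack at the unhindered CH2 is expected, and the product is kept away from acid because ynol ethers hydrate easily.

Step 12
Reactants: 18 pentacarbonyl{methoxy[1-((3R)-5,7-dimethoxy-6-(3-methylbut-2-en-1-yl)chroman-3-yl)ethenyl]carbene}chromium; 21 1-ethoxy-5-methylhex-4-en-1-yne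
Product: 22 5-[(3R)-5,7-dimethoxy-6-(3-methylbut-2-en-1-yl)chroman-3-yl]-2-ethoxy-4-methoxy-3-(3-methylbut-2-en-1-yl)phenol
Conditions: 21 (1.5 equiv), THF (0.05 M), 50 °C, Ar; then air, rt
Reagents that add atoms: none
Why: Thermal loss of one cis carbonyl ligand from 18 lets the alkyne bind; its prenyl-bearing carbon (C3', the nucleophilic β-carbon of the ynol ether) bonds to the electrophilic carbene carbon C2', and the metal moves to the ethoxy-bearing carbon C4', which is stabilised as a new donor-substituted carbene. Migration of a carbonyl ligand onto C4' gives the metal-bound dienylketene C6'H2=C1'–C2'(OMe)=C3'–C4'(OEt)=C5'=O. Ring B closes by a thermal disrotatory six-electron electrocyclisation joining C5' to C6'; the cyclohexadienone then tautomerises by loss of a C6' hydrogen to the phenol, first as its Cr(CO)3 complex, from which air removes the metal. The closest known reaction type is the Dötz benzannulation of alkenyl(alkoxy)carbene complexes of zerovalent chromium with alkynes, together with the insertion of heteroatom-substituted alkynes into metal–carbene bonds in this same orientation. No stereocentre is formed, and C3 is an sp3 spectator next to the reacting vinyl group in a neutral medium. The selectivity needed is alkyne orientation, and it rests on the polarisation of the ynol ether: the oxygen-bearing carbon is the better carbene-stabilising position and the remote carbon the nucleophilic one, while the ethoxy group and the prenyl CH2 are of similar size, so the steric term is small and does not oppose it. Alkyne insertion should outrun cyclopropanation of the three trisubstituted alkenes, and the alkene of 21 is too close to the alkyne for intramolecular capture by the intermediate carbene. The C5' hydroxyl and C2' methoxy groups come out para to each other as a direct result of the mechanism, which prepares step 13.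

Step 13
Reactants: 22 5-[(3R)-5,7-dimethoxy-6-(3-methylbut-2-en-1-yl)chroman-3-yl]-2-ethoxy-4-methoxy-3-(3-methylbut-2-en-1-yl)phenol
Product: 23 5-[(3R)-5,7-dimethoxy-6-(3-methylbut-2-en-1-yl)chroman-3-yl]-2-ethoxy-3-(3-methylbut-2-en-1-yl)cyclohexa-2,5-diene-1,4-dione
Conditions: (NH4)2Ce(NO3)6 (2.2 equiv), MeCN/H2O, 0 °C, 10 min
Reagents that add atoms: water, O
Why: Oxidative demethylation of a 4-methoxyphenol by tetravalent cerium: two-electron oxidation of the phenol, attack of water at C2' and loss of methanol. Ring A has no para oxygen pair and is oxidised more slowly, and short contact at 0 °C should spare the prenyl groups; if some oxidation ran with loss of the ethyl group instead, the other vinylogous ester would converge on 24 in step 14.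

Step 14
Reactants: 23 5-[(3R)-5,7-dimethoxy-6-(3-methylbut-2-en-1-yl)chroman-3-yl]-2-ethoxy-3-(3-methylbut-2-en-1-yl)cyclohexa-2,5-diene-1,4-dione
Product: 24 5-[(3R)-5,7-dimethoxy-6-(3-methylbut-2-en-1-yl)chroman-3-yl]-2-hydroxy-3-(3-methylbut-2-en-1-yl)cyclohexa-2,5-diene-1,4-dione
Conditions: LiOH (3 equiv), THF/H2O, 0 °C, Ar; then 0.5 M HCl, 0 °C, to pH 3–4
Reagents that add atoms: lithium hydroxide, [Li+].[OH-]
Why: Vinylogous saponification: hydroxide adds at C4' and ethoxide leaves, giving the hydroxyquinone anion, which resists further nucleophilic attack. The aryl methyl ethers of ring A are not vinylogous esters and stay, and the gentle cold acidification avoids closure of the C4' hydroxyl onto the C3' prenyl group.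

## Compound list

1 | 3,5-dimethoxyphenol | COc1cc(O)cc(OC)c1 | starting material
2 | (3,5-dimethoxyphenoxy)triisopropylsilane | COc1cc(O[Si](C(C)C)(C(C)C)C(C)C)cc(OC)c1 | intermediate
3 | prenyl bromide (1-bromo-3-methylbut-2-ene) | CC(C)=CCBr | starting material
4 | [2,6-dimethoxy-4-(triisopropylsilyloxy)phenyl]lithium | COc1cc(O[Si](C(C)C)(C(C)C)C(C)C)cc(OC)c1[Li] | intermediate (not isolated)
5 | [3,5-dimethoxy-4-(3-methylbut-2-en-1-yl)phenoxy]triisopropylsilane | COc1cc(O[Si](C(C)C)(C(C)C)C(C)C)cc(OC)c1CC=C(C)C | intermediate (not isolated)
6 | 3,5-dimethoxy-4-(3-methylbut-2-en-1-yl)phenol | COc1cc(O)cc(OC)c1CC=C(C)C | intermediate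
7 | 2-hydroxy-4,6-dimethoxy-5-(3-methylbut-2-en-1-yl)benzaldehyde | COc1cc(O)c(C=O)c(OC)c1CC=C(C)C | intermediate
8 | acrylonitrile | C=CC#N | starting material
9 | 5,7-dimethoxy-6-(3-methylbut-2-en-1-yl)-2H-chromene-3-carbonitrile | COc1cc2c(c(OC)c1CC=C(C)C)C=C(C#N)CO2 | intermediate
10 | 5,7-dimethoxy-6-(3-methylbut-2-en-1-yl)-2H-chromene-3-carboxylic acid | COc1cc2c(c(OC)c1CC=C(C)C)C=C(C(=O)O)CO2 | intermediate
11 | (3S)-5,7-dimethoxy-6-(3-methylbut-2-en-1-yl)chromane-3-carboxylic acid | COc1cc2c(c(OC)c1CC=C(C)C)C[C@H](C(=O)O)CO2 | intermediate
12 | (3S)-N-methoxy-N-methyl-5,7-dimethoxy-6-(3-methylbut-2-en-1-yl)chromane-3-carboxamide | COc1cc2c(c(OC)c1CC=C(C)C)C[C@H](C(=O)N(C)OC)CO2 | intermediate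
13 | 1-[(3S)-5,7-dimethoxy-6-(3-methylbut-2-en-1-yl)chroman-3-yl]ethan-1-one | COc1cc2c(c(OC)c1CC=C(C)C)C[C@H](C(C)=O)CO2 | intermediate
14 | N'-[(1E)-1-[(3R)-5,7-dimethoxy-6-(3-methylbut-2-en-1-yl)chroman-3-yl]ethylidene]-2,4,6-triisopropylbenzenesulfonohydrazide | COc1cc2c(c(OC)c1CC=C(C)C)C[C@H](/C(C)=N/NS(=O)(=O)c1c(C(C)C)cc(C(C)C)cc1C(C)C)CO2 | intermediate
15 | chromium hexacarbonyl, Cr(CO)6 | O=C=[Cr](=C=O)(=C=O)(=C=O)(=C=O)=C=O | starting material
16 | {1-[(3R)-5,7-dimethoxy-6-(3-methylbut-2-en-1-yl)chroman-3-yl]ethenyl}lithium | COc1cc2c(c(OC)c1CC=C(C)C)C[C@H](C([Li])=C)CO2 | intermediate (not isolated)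
17 | lithium pentacarbonyl{2-[(3R)-5,7-dimethoxy-6-(3-methylbut-2-en-1-yl)chroman-3-yl]prop-2-enoyl}chromate | COc1cc2c(c(OC)c1CC=C(C)C)C[C@H](C(=C)C([O-])=[Cr](=C=O)(=C=O)(=C=O)(=C=O)=C=O)CO2.[Li+] | intermediate (not isolated)
18 | pentacarbonyl{methoxy[1-((3R)-5,7-dimethoxy-6-(3-methylbut-2-en-1-yl)chroman-3-yl)ethenyl]carbene}chromium | COc1cc2c(c(OC)c1CC=C(C)C)C[C@H](C(=C)C(OC)=[Cr](=C=O)(=C=O)(=C=O)(=C=O)=C=O)CO2 | intermediate
19 | ethoxyacetylene | CCOC#C | starting material
20 | lithium ethoxyacetylide | CCOC#C[Li] | intermediate (not isolated)
21 | 1-ethoxy-5-methylhex-4-en-1-yne | CCOC#CCC=C(C)C | intermediate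
22 | 5-[(3R)-5,7-dimethoxy-6-(3-methylbut-2-en-1-yl)chroman-3-yl]-2-ethoxy-4-methoxy-3-(3-methylbut-2-en-1-yl)phenol | COc1cc2c(c(OC)c1CC=C(C)C)C[C@H](c1cc(O)c(OCC)c(CC=C(C)C)c1OC)CO2 | intermediate
23 | 5-[(3R)-5,7-dimethoxy-6-(3-methylbut-2-en-1-yl)chroman-3-yl]-2-ethoxy-3-(3-methylbut-2-en-1-yl)cyclohexa-2,5-diene-1,4-dione | COc1cc2c(c(OC)c1CC=C(C)C)C[C@H](C1=CC(=O)C(OCC)=C(CC=C(C)C)C1=O)CO2 | intermediate
24 | 5-[(3R)-5,7-dimethoxy-6-(3-methylbut-2-en-1-yl)chroman-3-yl]-2-hydroxy-3-(3-methylbut-2-en-1-yl)cyclohexa-2,5-diene-1,4-dione | COc1cc2c(c(OC)c1CC=C(C)C)C[C@H](C1=CC(=O)C(O)=C(CC=C(C)C)C1=O)CO2 | target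

## Step count and least certain steps

Total step count: 14. Longest linear sequence: 13 steps (steps 1 to 10 and 12 to 14); step 11 is a one-step branch.

**Step 12 (key step).** The most likely failure is stalling after alkyne insertion: the ethoxy group stabilises the new carbene at C4' and slows migration of a carbonyl ligand, so the metal may stay on C4' or the intermediate may drift to other products. Insertion in the opposite orientation is the second risk, since the steric bias is small. Fallback: 18 and 21 are combined at 25–40 °C under CO (1 atm), so that the inserted species is collected as the pentacarbonyl dienyl(ethoxy)carbene complex F1, with the carbene carbon and the vinyl group cis on the C2'=C3' bond. Irradiation of the dienyl(ethoxy)carbene complex F1 in THF (Pyrex-filtered Hg lamp) then drives the carbonyl insertion photochemically. The resulting ketene closes by the same six-electron electrocyclisation, and the route is rejoined at 22.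

**Step 10.** The vinyllithium 16 may be lost by proton transfer (from solvent, from remaining hydrazone, or through competing metalation of ring A at C8), and its addition to the sparingly soluble 15 may be incomplete. Equilibration of the dianion towards the C3 side would erode the stereocentre. Fallback: ketone 13 is condensed with N2H4·H2O in EtOH to give the N-unsubstituted hydrazone F2. Barton vinyl iodide synthesis (I2, 1,1,3,3-tetramethylguanidine, THF, 0 °C) converts the hydrazone F2 into the vinyl iodide F3. Iodine–lithium exchange on the vinyl iodide F3 with t-BuLi (2 equiv) at −78 °C generates 16 at a temperature where proton transfer is slow, and the route is rejoined at 16 and continues to 17 and 18 as in step 10.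

**Step 14.** Hydroxide may remove the C3 proton of 23 (γ to the C5' carbonyl) and cause epimerisation through the quinone methide tautomer, or add at the unsubstituted C6' instead of C4'. Fallback: the C4' oxygen is carried as a silyl ether so that no basic step is needed. Prenyl bromide 3 is alkylated with LiC≡CH·H2NCH2CH2NH2 in DMSO to give 5-methylhex-4-en-1-yne F4. The acetylide of 5-methylhex-4-en-1-yne F4 (n-BuLi) is oxidised with t-BuOOLi and the resulting ynolate is silylated with i-Pr3SiOTf to give the siloxyalkyne F5. Benzannulation of 18 with the siloxyalkyne F5, under the conditions of step 12, gives the C4' silyl ether phenol F6. Oxidation of the silyl ether phenol F6 with (NH4)2Ce(NO3)6 in aqueous MeCN forms the quinone, and the vinylogous silyl ester left at C4' hydrolyses in the acidic aqueous medium, so the route is rejoined directly at 24.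

**Step 6.** Facial selectivity may be poor because O1 offers a second binding site to the metal, and reduction of the C6 prenyl alkene may begin if forcing pressure is needed. Fallback: acid 10 is hydrogenated with Ru(OAc)2(rac-BINAP) to the racemic acid F7. Crystallisation of the racemic acid F7 with 1-phenylethylamine (the enantiomer that delivers the 3S acid) gives the less soluble diastereomeric ammonium salt F8. Acidification of the ammonium salt F8 returns the route to 11, so stereocontrol passes from the catalyst to a classical resolution.

**Step 2.** Metalation may occur next to the silyloxy group instead of between the methoxy groups, and the allylation may suffer halogen–metal exchange or allylic transposition. Fallback: 1,3-dimethoxybenzene F9 (purchased) is lithiated with n-BuLi at its only doubly activated position and alkylated with prenyl bromide 3 to give 1,3-dimethoxy-2-prenylbenzene F10. Iridium-catalysed C–H borylation of 1,3-dimethoxy-2-prenylbenzene F10 ([Ir(OMe)(cod)]2, 4,4'-di-tert-butyl-2,2'-bipyridine, B2pin2) takes place at the one ring position without an ortho substituent and gives the boronate F11. Oxidation of the boronate F11 with NaBO3·4H2O in THF/H2O gives the phenol, and the route is rejoined at 6.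

## Further compounds

F1 | step 12 | pentacarbonyl{ethoxy[3-((3R)-5,7-dimethoxy-6-(3-methylbut-2-en-1-yl)chroman-3-yl)-2-methoxy-1-(3-methylbut-2-en-1-yl)buta-1,3-dien-1-yl]carbene}chromium, carbene carbon and vinyl group cis | COc1cc2c(c(OC)c1CC=C(C)C)C[C@H](C(=C)/C(OC)=C(CC=C(C)C)\C(OCC)=[Cr](=C=O)(=C=O)(=C=O)(=C=O)=C=O)CO2
F2 | step 10 | 1-[(3R)-5,7-dimethoxy-6-(3-methylbut-2-en-1-yl)chroman-3-yl]ethan-1-one hydrazone | COc1cc2c(c(OC)c1CC=C(C)C)C[C@H](C(C)=NN)CO2
F3 | step 10 | (3S)-3-(1-iodoethenyl)-5,7-dimethoxy-6-(3-methylbut-2-en-1-yl)chromane | COc1cc2c(c(OC)c1CC=C(C)C)C[C@H](C(I)=C)CO2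
F4 | step 14 | 5-methylhex-4-en-1-yne | C#CCC=C(C)C
F5 | step 14 | triisopropyl[(5-methylhex-4-en-1-yn-1-yl)oxy]silane | CC(C)[Si](OC#CCC=C(C)C)(C(C)C)C(C)C
F6 | step 14 | 5-[(3R)-5,7-dimethoxy-6-(3-methylbut-2-en-1-yl)chroman-3-yl]-4-methoxy-3-(3-methylbut-2-en-1-yl)-2-(triisopropylsilyloxy)phenol | COc1cc2c(c(OC)c1CC=C(C)C)C[C@H](c1cc(O)c(O[Si](C(C)C)(C(C)C)C(C)C)c(CC=C(C)C)c1OC)CO2
F7 | step 6 | racemic 5,7-dimethoxy-6-(3-methylbut-2-en-1-yl)chromane-3-carboxylic acid | COc1cc2c(c(OC)c1CC=C(C)C)CC(C(=O)O)CO2
F8 | step 6 | 1-phenylethylammonium (3S)-5,7-dimethoxy-6-(3-methylbut-2-en-1-yl)chromane-3-carboxylate (hand of the amine not drawn) | COc1cc2c(c(OC)c1CC=C(C)C)C[C@H](C(=O)[O-])CO2.CC([NH3+])c1ccccc1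
F9 | step 2 | 1,3-dimethoxybenzene (purchased) | COc1cccc(OC)c1
F10 | step 2 | 1,3-dimethoxy-2-(3-methylbut-2-en-1-yl)benzene | COc1cccc(OC)c1CC=C(C)C
F11 | step 2 | 2-[3,5-dimethoxy-4-(3-methylbut-2-en-1-yl)phenyl]-4,4,5,5-tetramethyl-1,3,2-dioxaborolane | COc1cc(B2OC(C)(C)C(C)(C)O2)cc(OC)c1CC=C(C)C
A1 | alternative 1 | (3R)-3-[2-hydroxy-4,5-dimethoxy-3-(3-methylbut-2-en-1-yl)phenyl]-7-methoxy-6-(3-methylbut-2-en-1-yl)chroman-5-ol | COc1cc2c(c(O)c1CC=C(C)C)C[C@H](c1cc(OC)c(OC)c(CC=C(C)C)c1O)CO2
A2 | alternative 1 | (3R)-3-[4,5-dimethoxy-2-(2-methylbut-3-en-2-yloxy)phenyl]-7-methoxy-5-(2-methylbut-3-en-2-yloxy)chromane | COc1cc2c(c(OC(C)(C)C=C)c1)C[C@H](c1cc(OC)c(OC)cc1OC(C)(C)C=C)CO2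
A3 | alternative 2 | 2-[(2R)-3-(tert-butyldimethylsilyloxy)-2-[2,4,5-trimethoxy-3-(3-methylbut-2-en-1-yl)phenyl]propyl]-3,5-dimethoxy-4-(3-methylbut-2-en-1-yl)phenol | COc1cc(O)c(c(OC)c1CC=C(C)C)C[C@H](c1cc(OC)c(OC)c(CC=C(C)C)c1OC)CO[Si](C)(C)C(C)(C)C
A4 | alternative 2 | 3-methoxy-2-(3-methylbut-2-en-1-yl)cyclobut-2-en-1-one | COC1=C(CC=C(C)C)C(=O)C1
A5 | alternative 2 | tert-butyl{[(2R)-5-methoxy-2-[2,4,5-trimethoxy-3-(3-methylbut-2-en-1-yl)phenyl]pent-4-yn-1-yl]oxy}dimethylsilane | COC#CC[C@H](c1cc(OC)c(OC)c(CC=C(C)C)c1OC)CO[Si](C)(C)C(C)(C)C
A6 | alternative 3 | (3R)-5,7-dimethoxy-6-(3-methylbut-2-en-1-yl)-3-[2,4,5-trimethoxy-3-(3-methylbut-2-en-1-yl)phenyl]chroman-2-one | COc1cc2c(c(OC)c1CC=C(C)C)C[C@H](c1cc(OC)c(OC)c(CC=C(C)C)c1OC)C(=O)O2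
A7 | alternative 3 | 3,5-dimethoxy-6-methylidene-4-(3-methylbut-2-en-1-yl)cyclohexa-2,4-dien-1-one | C=C1C(=O)C=C(OC)C(CC=C(C)C)=C1OC
A8 | alternative 3 | 1-(1H-imidazol-1-yl)-2-[2,4,5-trimethoxy-3-(3-methylbut-2-en-1-yl)phenyl]ethan-1-one | COc1cc(CC(=O)n2ccnc2)c(OC)c(CC=C(C)C)c1OC
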